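Target in the cedar run still climbs at 5.40 × 10⁻⁴ M h⁻¹ between 11 h and 16 h, and the meeting opened on that number.

| flask | starting material | partner | free catalyst | time |
|---|---|---|---|---|
| cedar | 0.0500 M | 0.125 M | 5.00 × 10⁻⁴ M |  |
| elm | 0.0500 M | 0.190 M | 5.00 × 10⁻⁴ M |  |
| larch | 0.150 M | 0.125 M | 5.00 × 10⁻⁴ M |  |
| oak | 0.0500 M | 0.125 M | 7.50 × 10⁻⁴ M |  |
| ash | 0.0500 M | 0.370 M | 5.00 × 10⁻⁴ M | 16 h |

- cedar run (time / h: [target] / M): 2.7: 0.0108; 5.3: 0.0161; 8.0: 0.0201; 11: 0.0232; 13: 0.0245; 16: 0.0259
- elm run (time / h: [target] / M): 2.7: 0.0146; 5.3: 0.0204; 8.0: 0.0238; 11: 0.0269; 13: 0.0286; 16: 0.0306
- larch run (time / h: [target] / M): 2.7: 0.0230; 5.3: 0.0368; 8.0: 0.0479; 11: 0.0554; 13: 0.0607; 16: 0.0660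
- oak run (time / h: [target] / M): 2.7: 0.0137; 5.3: 0.0208; 8.0: 0.0245; 11: 0.0274; 13: 0.0291; 16: 0.0306

(readings scatter by 3 × 10⁻⁴ M)

- Overall: starting material + partner -> target, with free catalyst as catalyst.
- Constant volume, constant temperature.
- Readings of a species count what is bound in complexes too.
- "The second partner" is partner.
- An order is taken over about fifteen percent of the charge, up and down.

* apparent order in [free catalyst] of the starting rate, round the charge of the cedar run (the rate where two percent of its starting material have turned into target)
* apparent order in [starting material] of the starting rate, round the charge of the cedar run (the rate where two percent of its starting material have turned into target) (one fixed amount of target, the same in the runs compared)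
* target in the ash run at 16 h, as a share of the starting material charged

The first speaker proposed replacing that late stretch of the cedar curve by its mean. Over it, [starting material] averages 0.0255 M and [partner] averages 0.100 M, so dividing the slope by their product gives 0.211 M⁻¹ h⁻¹. She called this the tail constant, the late mean slope of target per unit of mean [starting material] times mean [partner].

A colleague asked what the averaging costs. The concentrations stray about 5.30 % from their means, so the error goes as its square, 0.281 %, which is less than the 15.7 % that scatter puts on the slope.

He then asked whether the tail was catalysed at all. The oak run, charged at 7.50 × 10⁻⁴ M against 5.00 × 10⁻⁴ M, climbs at 6.40 × 10⁻⁴ M h⁻¹ over the same hours. That gap from cedar is smaller than the 1.20 × 10⁻⁴ M h⁻¹ expected from scatter, so the meeting treated the tail as a route without catalyst.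

Two reckonings followed, both the meeting's own. Projecting the first two mean slopes of the cedar run back to the start gives about 0.00564 M h⁻¹. The tail constant at the charge gives 0.00132 M h⁻¹ of that, a share of 23.4 %. If the remainder is proportional to catalyst, the catalyst order is one minus that share, 0.766.

For the ash run, the cedar tail projected back to zero time leaves a catalysed burst of 0.0173 M. The elm run, with more partner, gives 0.0188 M, so the burst was held fixed. The remaining starting material then falls pseudo-first-order at a mean [partner] of 0.345 M, which gives 79.6 % of the charge as target at 16 h.

The forecast was then read out: 1.05, 0.7 and 72 %, the first on the ground that the match of the oak run to the cedar run on a stretched clock "points to a catalyst order of about 1". The meeting differed on the catalyst order and on ash, and took the forecast's figure for the order in starting material, having reckoned none of its own.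

The flask gives 0.81, 0.74 and 76.4 %.

    free catalyst + starting material ⇌ catalyst-substrate complex, settled at all times (12.80 M⁻¹)
    catalyst-substrate complex + partner → target + free catalyst + by-product (177.5 M⁻¹ h⁻¹)
    free catalyst + partner → spent catalyst + partner (2.491 M⁻¹ h⁻¹)
    starting material + partner → target (0.1814 M⁻¹ h⁻¹)

The two part over the uncatalysed conversion of starting material and partner into target. The simulated ash run without that conversion reaches 36.6 % at 16 h, against 76.4 % with it. Apply the tail constant to that run: the 63.4 % of starting material it leaves, decaying at the mean [partner] of ash, comes down to 19.8 % of the charge. The ash flask itself leaves 23.6 %.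

The numbers in the tables stem from a simulated flask for substances that don't exist.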